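**Plan**

1. Locants: ring 1 is the dihydrofuran ring that carries the 2,4-dihydroxyphenyl group (O1, C2, C3, C3a, C7a; benzene carbons C4–C7, with C5 bonded to C2′). Ring 2 is the other dihydrofuran ring (O1′, C2′, C3′, C3a′, C7a′; styryl group on C6′).
2. Cuts: the ten O-protecting groups; the C6′–vinyl bond; O1–C7a together with C3–C3a of ring 1; C2′–C3′ and O1′–C7a′ of ring 2.
3. Enabling feature: O1–C2–C3 is a 1,2-diarylethanol unit, that is a ring-opened stilbene oxide. C3a and C7a are neighbouring carbons of the central benzene ring and can be made a nucleophile/electrophile pair (C3a–Mg beside C7a–Br), so an oxirane can be inserted between them in one flask.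
4. Forward order: ring 2 first (SNAr ether assembly on a 2,6-difluorobenzophenone, then carbene C–H insertion); ring 1 by the arylative oxirane annulation, which also brings in the third stilbene unit; then the styryl arm (Suzuki–Miyaura) and global dealkylation.
5. Stereochemistry: C3 from a Shi epoxidation (inverted once in the annulation); C3′ from the chiral dirhodium carboxylate. Both rings form 2,3-cis, and C2 and C2′ are then brought to trans by acid-mediated equilibration.
6. Helpers removed later: tosylates on the 2,4-dioxygenated ring (stable oxirane, attack steered to C3), the I/Br pair, a tert-butyl ether that the carbene cannot reach, and an aryl chloride as latent styryl site.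

Key step: step 14

Remark: the senses of induction of the D-fructose-derived Shi ketone (R,R-oxirane from an E-stilbene) and of Rh2(R-PTAD)4 are taken by analogy with simpler substrates; the catalyst antipode would be used if the sense were reversed.

Step 1
Reactants: 1 4-bromo-2-hydroxybenzaldehyde
Product: 2 4-bromo-2-hydroxy-5-iodobenzaldehyde
Conditions: NIS, TsOH·H2O (cat.), MeCN, rt
Reagents that add atoms: N-iodosuccinimide O=C1CCC(=O)N1I
Why: Electrophilic aromatic iodination; the hydroxyl group directs para to itself (C5, also meta to the formyl group), the ortho site between OH and Br being crowded.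

Step 2
Reactants: 2 4-bromo-2-hydroxy-5-iodobenzaldehyde
Product: 3 2-(benzyloxy)-4-bromo-5-iodobenzaldehyde
Conditions: BnBr, K2CO3, DMF, rt
Reagents that add atoms: benzyl bromide BrCc1ccccc1
Why: Williamson ether synthesis on the phenoxide.

Step 3
Reactants: 3 2-(benzyloxy)-4-bromo-5-iodobenzaldehyde
Product: 4 [2-(benzyloxy)-4-bromo-5-iodophenyl]methanol
Conditions: NaBH4, MeOH/THF, 0 °C
Reagents that add atoms: none
Why: Borohydride reduction of the aldehyde; the aryl halides are untouched.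

Step 4
Reactants: 5 1-chloro-3,5-difluorobenzene; 6 3,5-bis(benzyloxy)benzaldehyde
Product: 8 racemic [3,5-bis(benzyloxy)phenyl](4-chloro-2,6-difluorophenyl)methanol, via aryllithium 7 (not isolated)
Conditions: LiN(iPr)2, THF, −78 °C; then 6, −78 °C to rt
Reagents that add atoms: none
Why: Directed ortho-lithiation at the most acidic C–H bond, between the two fluorines, followed by 1,2-addition to the aldehyde; the new carbinol center is racemic and is removed in step 5.

Step 5
Reactants: 8 racemic [3,5-bis(benzyloxy)phenyl](4-chloro-2,6-difluorophenyl)methanol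
Product: 9 [3,5-bis(benzyloxy)phenyl](4-chloro-2,6-difluorophenyl)methanone
Conditions: Dess–Martin periodinane, NaHCO3, CH2Cl2, rt
Reagents that add atoms: none
Why: Dess–Martin oxidation of the diarylcarbinol to the benzophenone, which activates both ortho fluorines for SNAr.

Step 6
Reactants: 9 [3,5-bis(benzyloxy)phenyl](4-chloro-2,6-difluorophenyl)methanone
Product: 10 [3,5-bis(benzyloxy)phenyl](2-tert-butoxy-4-chloro-6-fluorophenyl)methanone
Conditions: KOtBu (1 equiv), THF, −20 to 0 °C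
Reagents that add atoms: potassium tert-butoxide CC(C)(C)[O-].[K+]
Why: SNAr at one of the two equivalent fluorines ortho to the ketone; the first alkoxy group slows a second substitution, fluoride leaves far faster than the para chloride, and the tert-butyl ether has no C–H bond within reach of the later carbene.

Step 7
Reactants: 10 [3,5-bis(benzyloxy)phenyl](2-tert-butoxy-4-chloro-6-fluorophenyl)methanone; 4 [2-(benzyloxy)-4-bromo-5-iodophenyl]methanol
Product: 11 [3,5-bis(benzyloxy)phenyl]{2-{[2-(benzyloxy)-4-bromo-5-iodophenyl]methoxy}-6-tert-butoxy-4-chlorophenyl}methanone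
Conditions: 4, NaH, THF/DMF, 0 °C; then 10, 50 °C
Reagents that add atoms: none
Why: Second SNAr by the sodium alkoxide of 4 at the remaining fluorine ortho to the ketone forms the O1′–C7a′ aryl benzyl ether whose CH2 becomes C2′.

Step 8
Reactants: 11 [3,5-bis(benzyloxy)phenyl]{2-{[2-(benzyloxy)-4-bromo-5-iodophenyl]methoxy}-6-tert-butoxy-4-chlorophenyl}methanone
Product: 12 hydrazone of ketone 11 (C=N geometry not defined)
Conditions: N2H4 (anhydrous, excess), AcOH (cat.), EtOH, 80 °C, sealed vessel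
Reagents that add atoms: hydrazine NN
Why: Hydrazone condensation of the diaryl ketone; no ortho fluorine is left that could close an indazole.

Step 9
Reactants: 12 hydrazone of ketone 11
Product: 14 (2S,3R)-2-[2-(benzyloxy)-4-bromo-5-iodophenyl]-3-[3,5-bis(benzyloxy)phenyl]-4-tert-butoxy-6-chloro-2,3-dihydro-1-benzofuran, via diaryldiazomethane 13 (not isolated)
Conditions: MnO2, CH2Cl2, 0 °C; filtration; then Rh2(R-PTAD)4 {dirhodium tetrakis[(R)-N-phthaloyl-(1-adamantyl)glycinate], 1 mol%}, CH2Cl2, −20 °C to rt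
Reagents that add atoms: none
Why: MnO2 oxidises the hydrazone to the diaryldiazomethane, and the chiral dirhodium carboxylate forms a donor/donor carbene that inserts into the benzylic ether C–H bond (intramolecular 1,5 C–H insertion) to close C2′–C3′; C3′ should be set by the catalyst and C2′ should arise cis to it in the concerted insertion.

Step 10
Reactants: 15 2,4-dihydroxybenzaldehyde
Product: 16 4-formyl-1,3-phenylene bis(4-methylbenzenesulfonate)
Conditions: TsCl, Et3N, DMAP (cat.), CH2Cl2, 0 °C to rt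
Reagents that add atoms: 4-toluenesulfonyl chloride Cc1ccc(cc1)S(Cl)(=O)=O
Why: Sulfonylation of both phenols; the electron-poor tosylates make the later oxirane stable and bias its opening.

Step 11
Reactants: 17 3,5-bis(benzyloxy)benzyl bromide
Product: 18 diethyl [3,5-bis(benzyloxy)benzyl]phosphonate
Conditions: P(OEt)3, neat, 140 °C
Reagents that add atoms: triethyl phosphite CCOP(OCC)OCC
Why: Michaelis–Arbuzov reaction of the benzylic bromide.

Step 12
Reactants: 18 diethyl [3,5-bis(benzyloxy)benzyl]phosphonate; 16 4-formyl-1,3-phenylene bis(4-methylbenzenesulfonate)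
Product: 19 4-{(E)-2-[3,5-bis(benzyloxy)phenyl]ethenyl}-1,3-phenylene bis(4-methylbenzenesulfonate)
Conditions: 18, NaH, THF, 0 °C; then 16, 0 °C to rt
Reagents that add atoms: none
Why: Horner–Wadsworth–Emmons olefination with the benzylic phosphonate anion, E-selective; aryl tosylates should tolerate NaH at 0 °C.

Step 13
Reactants: 19 4-{(E)-2-[3,5-bis(benzyloxy)phenyl]ethenyl}-1,3-phenylene bis(4-methylbenzenesulfonate)
Product: 20 4-{(2R,3R)-3-[3,5-bis(benzyloxy)phenyl]oxiran-2-yl}-1,3-phenylene bis(4-methylbenzenesulfonate)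
Conditions: D-fructose-derived Shi ketone (30 mol%), KHSO5 (as Oxone), K2CO3, Bu4NHSO4, MeCN/dimethoxymethane/aqueous buffer (pH 10.5), 0 °C
Reagents that add atoms: potassium peroxymonosulfate [K+].[O-]S(=O)(=O)OO
Why: Shi epoxidation by the chiral dioxirane through the spiro transition state should give the trans (R,R)-oxirane, which fixes the configuration of the carbon that becomes C3.

Step 14
Reactants: 14 (2S,3R)-2-[2-(benzyloxy)-4-bromo-5-iodophenyl]-3-[3,5-bis(benzyloxy)phenyl]-4-tert-butoxy-6-chloro-2,3-dihydro-1-benzofuran; 20 4-{(2R,3R)-3-[3,5-bis(benzyloxy)phenyl]oxiran-2-yl}-1,3-phenylene bis(4-methylbenzenesulfonate)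
Product: 23 (2S,3R)-6-(benzyloxy)-3-[3,5-bis(benzyloxy)phenyl]-5-[(2S,3R)-3-[3,5-bis(benzyloxy)phenyl]-4-tert-butoxy-6-chloro-2,3-dihydro-1-benzofuran-2-yl]-2-[2,4-bis(tosyloxy)phenyl]-2,3-dihydro-1-benzofuran, via arylmagnesium chloride 21 (not isolated), via bromo alkoxide 22 (not isolated)
Conditions: 14, iPrMgCl·LiCl, THF, −40 °C; CuI (10 mol%), then 20, −30 to 0 °C; then Pd(OAc)2 (5 mol%), 2-(di-tert-butylphosphino)-1,1′-binaphthyl (7 mol%), toluene, 70 °C, same flask
Reagents that add atoms: none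
Why: Iodine–magnesium exchange at C3a (faster than at the C7a bromide) gives arylmagnesium 21, whose arylcopper form opens oxirane 20 by backside attack at the benzylic carbon that becomes C3, and the chloromagnesium alkoxide 22 so released is joined to C7a by palladium-catalysed C–O reductive elimination from a six-membered aryl(alkoxo)palladium chelate, so that C3–C3a and O1–C7a form in one flask. The closest known reaction types are the copper-catalysed ring opening of epoxides by aryl Grignard reagents and the palladium-catalysed intramolecular etherification of aryl bromides with secondary alcohols. The five-membered ring closes by attack of O1 on C7a of the benzene ring, formally a 5-exo closure at an sp2 carbon that runs through oxidative addition and reductive elimination. C3 is set by inversion at the oxirane carbon (3R in 20, 3R in 23 after the change in ligand ranking) and C2 keeps its C–O bond and configuration (2S in 23), so the ring forms 2,3-cis and C2 is corrected in step 17. The step needs attack at C3 and not at C2 of the oxirane: the ortho-tosyloxy group shields C2 and the doubly sulfonylated ring disfavours positive charge at C2 in the magnesium-assisted opening, whereas the 3,5-bis(benzyloxy)phenyl ring on C3 has no ortho substituent. It also needs the bromide, the aryl chloride and the aryl tosylates to survive the exchange and the opening at or below 0 °C, which they should.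

Step 15
Reactants: 23 bis(dihydrobenzofuran) ditosylate (as named in step 14)
Product: 24 (2S,3R)-6-(benzyloxy)-3-[3,5-bis(benzyloxy)phenyl]-5-[(2S,3R)-3-[3,5-bis(benzyloxy)phenyl]-4-tert-butoxy-6-chloro-2,3-dihydro-1-benzofuran-2-yl]-2-(2,4-dihydroxyphenyl)-2,3-dihydro-1-benzofuran
Conditions: Mg turnings, MeOH/THF, rt
Reagents that add atoms: none
Why: Reductive S–O cleavage of the two aryl tosylates by electron transfer from magnesium in methanol, which should leave the benzyl and tert-butyl ethers, the aryl chloride and both dihydrofuran rings alone.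

Step 16
Reactants: 24 resorcinol from step 15
Product: 25 (2S,3R)-6-(benzyloxy)-2-[2,4-bis(benzyloxy)phenyl]-3-[3,5-bis(benzyloxy)phenyl]-5-[(2S,3R)-3-[3,5-bis(benzyloxy)phenyl]-4-tert-butoxy-6-chloro-2,3-dihydro-1-benzofuran-2-yl]-2,3-dihydro-1-benzofuran
Conditions: BnBr, K2CO3, DMF, rt
Reagents that add atoms: benzyl bromide BrCc1ccccc1
Why: Williamson benzylation of the two phenols, so that the aryl group on C2 is electron-rich again and the protecting groups are uniform.

Step 17
Reactants: 25 cis,cis compound from step 16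
Product: 26 (2R,3R)-6-(benzyloxy)-2-[2,4-bis(benzyloxy)phenyl]-3-[3,5-bis(benzyloxy)phenyl]-5-[(2R,3R)-3-[3,5-bis(benzyloxy)phenyl]-4-tert-butoxy-6-chloro-2,3-dihydro-1-benzofuran-2-yl]-2,3-dihydro-1-benzofuran
Conditions: TFA (2 vol%), CH2Cl2, 0 °C
Reagents that add atoms: none
Why: Acid-mediated epimerisation: each C2–O bond is a benzylic aryl ether on an ortho,para-dioxygenated ring, so reversible ionisation and reclosure should bring C2 and C2′ to the more stable 2,3-trans arrangement, while C3 and C3′, which are not part of the ionising bond, keep their configuration.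

Step 18
Reactants: 27 2,4-bis(benzyloxy)benzaldehyde
Product: 28 2-{(E)-2-[2,4-bis(benzyloxy)phenyl]ethenyl}-4,4,5,5-tetramethyl-1,3,2-dioxaborolane
Conditions: bis[(pinacolato)boryl]methane, lithium 2,2,6,6-tetramethylpiperidide, THF, −78 to 0 °C
Reagents that add atoms: bis[(pinacolato)boryl]methane CC1(C)OB(CB2OC(C)(C)C(C)(C)O2)OC1(C)C
Why: Boron-Wittig olefination: the lithiated geminal bis(boronate) adds to the aldehyde and B–O elimination should give the E-alkenylboronate.

Step 19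
Reactants: 26 trans,trans aryl chloride from step 17; 28 2-{(E)-2-[2,4-bis(benzyloxy)phenyl]ethenyl}-4,4,5,5-tetramethyl-1,3,2-dioxaborolane
Product: 29 (2R,3R)-6-(benzyloxy)-2-[2,4-bis(benzyloxy)phenyl]-3-[3,5-bis(benzyloxy)phenyl]-5-[(2R,3R)-6-{(E)-2-[2,4-bis(benzyloxy)phenyl]ethenyl}-3-[3,5-bis(benzyloxy)phenyl]-4-tert-butoxy-2,3-dihydro-1-benzofuran-2-yl]-2,3-dihydro-1-benzofuran
Conditions: Pd(OAc)2 (5 mol%), SPhos (10 mol%), K3PO4, 1,4-dioxane/H2O, 80 °C
Reagents that add atoms: none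
Why: Suzuki–Miyaura coupling of the aryl chloride with the alkenylboronate under a dialkylbiarylphosphine palladium catalyst, with retention of the E geometry.

Step 20
Reactants: 29 protected target from step 19
Product: 30 target
Conditions: BCl3, pentamethylbenzene, CH2Cl2, −78 °C; MeOH, then aqueous work-up
Reagents that add atoms: none
Why: Lewis-acid dealkylation with BCl3 and pentamethylbenzene as a non-basic cation scavenger at low temperature should cleave the nine benzyl ethers and the tert-butyl ether without reducing the stilbene.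

**Compound list**

1 | 4-bromo-2-hydroxybenzaldehyde | O=Cc1ccc(Br)cc1O | starting material
2 | 4-bromo-2-hydroxy-5-iodobenzaldehyde | O=Cc1cc(I)c(Br)cc1O | intermediate
3 | 2-(benzyloxy)-4-bromo-5-iodobenzaldehyde | O=Cc1cc(I)c(Br)cc1OCc1ccccc1 | intermediate
4 | [2-(benzyloxy)-4-bromo-5-iodophenyl]methanol | OCc1cc(I)c(Br)cc1OCc1ccccc1 | intermediate
5 | 1-chloro-3,5-difluorobenzene | Fc1cc(Cl)cc(F)c1 | starting material
6 | 3,5-bis(benzyloxy)benzaldehyde | O=Cc1cc(OCc2ccccc2)cc(OCc2ccccc2)c1 | starting material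
7 | (4-chloro-2,6-difluorophenyl)lithium | [Li]c1c(F)cc(Cl)cc1F | intermediate
8 | racemic [3,5-bis(benzyloxy)phenyl](4-chloro-2,6-difluorophenyl)methanol | OC(c1cc(OCc2ccccc2)cc(OCc2ccccc2)c1)c1c(F)cc(Cl)cc1F | intermediate
9 | [3,5-bis(benzyloxy)phenyl](4-chloro-2,6-difluorophenyl)methanone | O=C(c1cc(OCc2ccccc2)cc(OCc2ccccc2)c1)c1c(F)cc(Cl)cc1F | intermediate
10 | [3,5-bis(benzyloxy)phenyl](2-tert-butoxy-4-chloro-6-fluorophenyl)methanone | O=C(c1cc(OCc2ccccc2)cc(OCc2ccccc2)c1)c1c(F)cc(Cl)cc1OC(C)(C)C | intermediate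
11 | [3,5-bis(benzyloxy)phenyl]{2-{[2-(benzyloxy)-4-bromo-5-iodophenyl]methoxy}-6-tert-butoxy-4-chlorophenyl}methanone | O=C(c1cc(OCc2ccccc2)cc(OCc2ccccc2)c1)c1c(OCc2cc(I)c(Br)cc2OCc2ccccc2)cc(Cl)cc1OC(C)(C)C | intermediate
12 | hydrazone of ketone 11 | NN=C(c1cc(OCc2ccccc2)cc(OCc2ccccc2)c1)c1c(OCc2cc(I)c(Br)cc2OCc2ccccc2)cc(Cl)cc1OC(C)(C)C | intermediate
13 | diaryldiazomethane from 12 | [N-]=[N+]=C(c1cc(OCc2ccccc2)cc(OCc2ccccc2)c1)c1c(OCc2cc(I)c(Br)cc2OCc2ccccc2)cc(Cl)cc1OC(C)(C)C | intermediate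
14 | (2S,3R)-2-[2-(benzyloxy)-4-bromo-5-iodophenyl]-3-[3,5-bis(benzyloxy)phenyl]-4-tert-butoxy-6-chloro-2,3-dihydro-1-benzofuran (2,3-cis) | c1ccccc1COc1cc(Br)c(I)cc1[C@H]1Oc2cc(Cl)cc(OC(C)(C)C)c2[C@H]1c1cc(OCc2ccccc2)cc(OCc2ccccc2)c1 | intermediate
15 | 2,4-dihydroxybenzaldehyde | O=Cc1ccc(O)cc1O | starting material
16 | 4-formyl-1,3-phenylene bis(4-methylbenzenesulfonate) | O=Cc1ccc(OS(=O)(=O)c2ccc(C)cc2)cc1OS(=O)(=O)c1ccc(C)cc1 | intermediate
17 | 3,5-bis(benzyloxy)benzyl bromide | BrCc1cc(OCc2ccccc2)cc(OCc2ccccc2)c1 | starting material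
18 | diethyl [3,5-bis(benzyloxy)benzyl]phosphonate | CCOP(=O)(OCC)Cc1cc(OCc2ccccc2)cc(OCc2ccccc2)c1 | intermediate
19 | 4-{(E)-2-[3,5-bis(benzyloxy)phenyl]ethenyl}-1,3-phenylene bis(4-methylbenzenesulfonate) | Cc1ccc(cc1)S(=O)(=O)Oc1ccc(/C=C/c2cc(OCc3ccccc3)cc(OCc3ccccc3)c2)c(OS(=O)(=O)c2ccc(C)cc2)c1 | intermediate
20 | 4-{(2R,3R)-3-[3,5-bis(benzyloxy)phenyl]oxiran-2-yl}-1,3-phenylene bis(4-methylbenzenesulfonate) (trans) | c1c(OCc2ccccc2)cc(OCc2ccccc2)cc1[C@H]1O[C@@H]1c1ccc(OS(=O)(=O)c2ccc(C)cc2)cc1OS(=O)(=O)c1ccc(C)cc1 | intermediate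
21 | {4-(benzyloxy)-2-bromo-5-[(2S,3R)-3-[3,5-bis(benzyloxy)phenyl]-4-tert-butoxy-6-chloro-2,3-dihydro-1-benzofuran-2-yl]phenyl}magnesium chloride | c1ccccc1COc1cc(Br)c([Mg]Cl)cc1[C@H]1Oc2cc(Cl)cc(OC(C)(C)C)c2[C@H]1c1cc(OCc2ccccc2)cc(OCc2ccccc2)c1 | intermediate
22 | chloromagnesium (1S,2R)-2-{4-(benzyloxy)-2-bromo-5-[(2S,3R)-3-[3,5-bis(benzyloxy)phenyl]-4-tert-butoxy-6-chloro-2,3-dihydro-1-benzofuran-2-yl]phenyl}-2-[3,5-bis(benzyloxy)phenyl]-1-[2,4-bis(tosyloxy)phenyl]ethan-1-olate | c1c(OCc2ccccc2)cc(OCc2ccccc2)cc1[C@@H]([C@H](O[Mg]Cl)c1ccc(OS(=O)(=O)c2ccc(C)cc2)cc1OS(=O)(=O)c1ccc(C)cc1)c1cc([C@H]2Oc3cc(Cl)cc(OC(C)(C)C)c3[C@H]2c2cc(OCc3ccccc3)cc(OCc3ccccc3)c2)c(OCc2ccccc2)cc1Br | intermediate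
23 | (2S,3R)-6-(benzyloxy)-3-[3,5-bis(benzyloxy)phenyl]-5-[(2S,3R)-3-[3,5-bis(benzyloxy)phenyl]-4-tert-butoxy-6-chloro-2,3-dihydro-1-benzofuran-2-yl]-2-[2,4-bis(tosyloxy)phenyl]-2,3-dihydro-1-benzofuran | c1c(OCc2ccccc2)cc(OCc2ccccc2)cc1[C@@H]1c2cc([C@H]3Oc4cc(Cl)cc(OC(C)(C)C)c4[C@H]3c3cc(OCc4ccccc4)cc(OCc4ccccc4)c3)c(OCc3ccccc3)cc2O[C@@H]1c1ccc(OS(=O)(=O)c2ccc(C)cc2)cc1OS(=O)(=O)c1ccc(C)cc1 | intermediate
24 | 2-(2,4-dihydroxyphenyl) analogue of 23 | c1c(OCc2ccccc2)cc(OCc2ccccc2)cc1[C@@H]1c2cc([C@H]3Oc4cc(Cl)cc(OC(C)(C)C)c4[C@H]3c3cc(OCc4ccccc4)cc(OCc4ccccc4)c3)c(OCc3ccccc3)cc2O[C@@H]1c1ccc(O)cc1O | intermediate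
25 | 2-[2,4-bis(benzyloxy)phenyl] analogue of 23 (rings 1 and 2 both 2,3-cis) | c1c(OCc2ccccc2)cc(OCc2ccccc2)cc1[C@@H]1c2cc([C@H]3Oc4cc(Cl)cc(OC(C)(C)C)c4[C@H]3c3cc(OCc4ccccc4)cc(OCc4ccccc4)c3)c(OCc3ccccc3)cc2O[C@@H]1c1ccc(OCc2ccccc2)cc1OCc1ccccc1 | intermediate
26 | (2R,3R)-6-(benzyloxy)-2-[2,4-bis(benzyloxy)phenyl]-3-[3,5-bis(benzyloxy)phenyl]-5-[(2R,3R)-3-[3,5-bis(benzyloxy)phenyl]-4-tert-butoxy-6-chloro-2,3-dihydro-1-benzofuran-2-yl]-2,3-dihydro-1-benzofuran | c1c(OCc2ccccc2)cc(OCc2ccccc2)cc1[C@@H]1c2cc([C@@H]3Oc4cc(Cl)cc(OC(C)(C)C)c4[C@H]3c3cc(OCc4ccccc4)cc(OCc4ccccc4)c3)c(OCc3ccccc3)cc2O[C@H]1c1ccc(OCc2ccccc2)cc1OCc1ccccc1 | intermediate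
27 | 2,4-bis(benzyloxy)benzaldehyde | O=Cc1ccc(OCc2ccccc2)cc1OCc1ccccc1 | starting material
28 | 2-{(E)-2-[2,4-bis(benzyloxy)phenyl]ethenyl}-4,4,5,5-tetramethyl-1,3,2-dioxaborolane | CC1(C)OB(/C=C/c2ccc(OCc3ccccc3)cc2OCc2ccccc2)OC1(C)C | intermediate
29 | nona-O-benzyl 4′-O-tert-butyl derivative of the target | c1c(OCc2ccccc2)cc(OCc2ccccc2)cc1[C@@H]1c2cc([C@@H]3Oc4cc(/C=C/c5ccc(OCc6ccccc6)cc5OCc5ccccc5)cc(OC(C)(C)C)c4[C@H]3c3cc(OCc4ccccc4)cc(OCc4ccccc4)c3)c(OCc3ccccc3)cc2O[C@H]1c1ccc(OCc2ccccc2)cc1OCc1ccccc1 | intermediate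
30 | target | Oc1cc(O)cc([C@@H]2c3cc([C@@H]4Oc5cc(/C=C/c6ccc(O)cc6O)cc(O)c5[C@H]4c4cc(O)cc(O)c4)c(O)cc3O[C@H]2c2ccc(O)cc2O)c1 | target

**Totals and risks**

Total step count: 20. Longest linear sequence: 12 steps (steps 4, 5, 6, 7, 8, 9, 14, 15, 16, 17, 19, 20).

Steps most likely to fail:

Step 14. What may go wrong: loss of regiocontrol in the oxirane opening (attack at C2), or β-hydride loss from the palladium alkoxide before C–O bond formation. Fallback: the same two bonds are made at the benzofuran oxidation level. Setting out from 14, palladium-catalysed ketone α-arylation at the iodide followed by intramolecular enolate O-arylation at the bromide (Pd2(dba)3, Xantphos, Cs2CO3, toluene, 110 °C) is run with 1-[2,4-bis(benzyloxy)phenyl]-2-[3,5-bis(benzyloxy)phenyl]ethan-1-one F1 (from Friedel–Crafts acylation of 1,3-bis(benzyloxy)benzene with [3,5-bis(benzyloxy)phenyl]acetic acid) and should give the 2,3-diarylbenzofuran F2. Ionic hydrogenation (Et3SiH, TFA, CH2Cl2) should then give ring 1 as the trans isomer, epimerise C2′ of ring 2 to trans and cleave the tert-butyl ether, giving the phenol F3. Ring 1 is not under reagent control here, so F3 must be separated from its ring-1 diastereomer; the enantioenriched ring 2 makes the two products diastereomers. Suzuki–Miyaura coupling with 28 under the conditions of step 19 should give the stilbene F4, which comes back to the route at 30 through the conditions of step 20.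

Step 8. What may go wrong: steric blocking of hydrazine addition at the doubly ortho-substituted ketone. Fallback: the carbonyl group is activated as the thioketone. Setting out from 11, Lawesson's reagent (toluene, 90 °C) should give the thioketone F5, which should condense with hydrazine at room temperature and come back to the route at 12.

Step 20. What may go wrong: irreversible capture of the benzylic C2 and C2′ cations formed when the Lewis acid opens the dihydrofuran rings, or cationic cyclisation of the electron-rich stilbene. Fallback: the ethers are cleaved before the alkene exists and the styryl arm is attached last. Setting out from 26, BCl3 and pentamethylbenzene at −78 °C should give the octaphenol aryl chloride F6. In parallel, 2,4-bis(tert-butyldimethylsilyloxy)benzaldehyde F7 (from 15, tert-butyldimethylsilyl chloride, imidazole, DMF) is converted under the conditions of step 18 to the alkenylboronate F8. Suzuki–Miyaura coupling of F6 with F8 (Pd(OAc)2, SPhos, K3PO4, degassed dioxane/water) should give the bis-silyl ether F9, and buffered fluoride (Bu4NF, AcOH, THF, 0 °C) comes back to the route at 30.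

**Further compounds**

F1 | step 14 | 1-[2,4-bis(benzyloxy)phenyl]-2-[3,5-bis(benzyloxy)phenyl]ethan-1-one | O=C(Cc1cc(OCc2ccccc2)cc(OCc2ccccc2)c1)c1ccc(OCc2ccccc2)cc1OCc1ccccc1
F2 | step 14 | 6-(benzyloxy)-2-[2,4-bis(benzyloxy)phenyl]-3-[3,5-bis(benzyloxy)phenyl]-5-[(2S,3R)-3-[3,5-bis(benzyloxy)phenyl]-4-tert-butoxy-6-chloro-2,3-dihydro-1-benzofuran-2-yl]-1-benzofuran | c1c(OCc2ccccc2)cc(OCc2ccccc2)cc1-c1c2cc([C@H]3Oc4cc(Cl)cc(OC(C)(C)C)c4[C@H]3c3cc(OCc4ccccc4)cc(OCc4ccccc4)c3)c(OCc3ccccc3)cc2oc1-c1ccc(OCc2ccccc2)cc1OCc1ccccc1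
F3 | step 14 | 4′-hydroxy analogue of 26 (tert-butyl ether cleaved) | c1c(OCc2ccccc2)cc(OCc2ccccc2)cc1[C@@H]1c2cc([C@@H]3Oc4cc(Cl)cc(O)c4[C@H]3c3cc(OCc4ccccc4)cc(OCc4ccccc4)c3)c(OCc3ccccc3)cc2O[C@H]1c1ccc(OCc2ccccc2)cc1OCc1ccccc1
F4 | step 14 | 4′-hydroxy analogue of 29 | c1c(OCc2ccccc2)cc(OCc2ccccc2)cc1[C@@H]1c2cc([C@@H]3Oc4cc(/C=C/c5ccc(OCc6ccccc6)cc5OCc5ccccc5)cc(O)c4[C@H]3c3cc(OCc4ccccc4)cc(OCc4ccccc4)c3)c(OCc3ccccc3)cc2O[C@H]1c1ccc(OCc2ccccc2)cc1OCc1ccccc1
F5 | step 8 | thioketone of 11 | S=C(c1cc(OCc2ccccc2)cc(OCc2ccccc2)c1)c1c(OCc2cc(I)c(Br)cc2OCc2ccccc2)cc(Cl)cc1OC(C)(C)C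
F6 | step 20 | 6′-chloro analogue of the target lacking the styryl group (octaphenol) | Oc1cc(O)cc([C@@H]2c3cc([C@@H]4Oc5cc(Cl)cc(O)c5[C@H]4c4cc(O)cc(O)c4)c(O)cc3O[C@H]2c2ccc(O)cc2O)c1
F7 | step 20 | 2,4-bis(tert-butyldimethylsilyloxy)benzaldehyde | O=Cc1ccc(O[Si](C)(C)C(C)(C)C)cc1O[Si](C)(C)C(C)(C)C
F8 | step 20 | 2-{(E)-2-[2,4-bis(tert-butyldimethylsilyloxy)phenyl]ethenyl}-4,4,5,5-tetramethyl-1,3,2-dioxaborolane | CC1(C)OB(/C=C/c2ccc(O[Si](C)(C)C(C)(C)C)cc2O[Si](C)(C)C(C)(C)C)OC1(C)C
F9 | step 20 | bis(tert-butyldimethylsilyl) ether of the target at the styryl resorcinol ring | Oc1cc(O)cc([C@@H]2c3cc([C@@H]4Oc5cc(/C=C/c6ccc(O[Si](C)(C)C(C)(C)C)cc6O[Si](C)(C)C(C)(C)C)cc(O)c5[C@H]4c4cc(O)cc(O)c4)c(O)cc3O[C@H]2c2ccc(O)cc2O)c1
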